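An order taken at a fixed conversion is easily read as an order at a fixed time, but the two differ, since in this flask more free catalyst also brings the moment of looking forward.

| setting | spring | flask |
|---|---|---|
| substrate | 0.20 M | 0.20 M |
| reagent | 3 equiv | 1.50 equiv |
| free catalyst | 10 mol% | 10 mol% |
| remark | run made earlier |  |

spring run (percent of the substrate charged)

| time / min | product / % | substrate / % |
|---|---|---|
| 2.00 | 57.7 | 0.6 |
| 4.00 | 82.9 | 0 |
| 5.00 | 88.2 | 0.9 |
| 8.00 | 94.8 | 0 |
| 10.0 | 96.3 | 0.6 |

(scatter of a reading: 0.5 percentage points)

* apparent order in free catalyst when 20% of the substrate are converted (percent change of the rate of making product for one percent more free catalyst charged)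

I ran this flask in slow motion from the spring run. In the first instants free catalyst opens substrate, a step with no reagent in it. The spring run read 0.6% substrate at 2.00 min, and as first-order decay that puts 20% conversion near 0.0872 min, an estimate that carries the scatter of that reading. This flask has the same charges of substrate and free catalyst as the spring run, so I used that time here.

In the middle, product comes from catalyst intermediate and reagent. The spring run made 57.7% by 2.00 min, on average one product per catalyst every 0.347 min. With half the reagent I took 0.693 min for this flask.

I called the time to the chosen conversion over this turnover time the look ratio, here 0.126, below one. So I expected the look to fall in the induction period, with catalyst intermediate still filling. There free catalyst multiplies the binding rate and divides the time to the look, so the charge cancels, and that case is the zero of my scale. The opposite end, with catalyst intermediate following open intermediate while free catalyst stays near its charge, gives order one. The end of the run, a drain of the open pool, lies after the look, which I expected within the first turnover. I committed to an order nearer zero than one.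

The forecast gave 0.96, holding that “at fixed conversion the rate should be nearly proportional to the charge”. The simulation gave 0.27.

    substrate + free catalyst → free catalyst + open intermediate (k = 6.70 /M/s)
    free catalyst + open intermediate ⇌ catalyst intermediate (K = 10.0 /M, k = 0.530 /M/s)
    reagent + catalyst intermediate → free catalyst + product (k = 0.850 /M/s)
    2 substrate → homo dimer (k = 0.0250 /M/s)

In this flask the look came at 1.57 s, a look ratio of 0.0378, and by 3.00 min substrate stood at 0%, open intermediate at 30.4%, product at 64.4%, with 14.2% of the catalyst as catalyst intermediate. At 0.257 min, a look ratio of 0.371, the rate was 14 times that at the look, and by 15.0 min product stood at 95.9% beside 3.76% homo dimer.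

(All runs were computed for an exercise; noise was put on by code.)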